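## Retrosynthetic overview

1. Cut the central sp2–sp2 bond of the (E,E)-diene. This gives a Suzuki–Miyaura union of an oxanyl (E)-alkenylboronate (fragment 1, C10) with a cyclohexyl (E)-alkenyl iodide (fragment 2, C10).
2. Fragment 1: the 3-bromo-2,2-dimethyloxane comes from a stereospecific oxolane-to-oxane ring expansion of a 2-(oxolan-2-yl)propan-2-ol through a bicyclic oxonium ion, where C–O is replaced by C–Br with inversion.
3. The trans-oxolane comes from Shi epoxidation and 5-exo closure of (R)-dehydrolinalool. That alcohol is built from (S)-2-methylglycidol, prenyl chloride and one carbon from the Ohira–Bestmann reagent.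
4. Fragment 2: the syn-bromohydrin comes from MeMgBr addition to the equatorial α-bromoketone, which is made with NBS from a silyl enol ether. The (E)-iodoalkene comes from methylalumination of an alkyne.
5. The carbocycle comes from an enantioselective Diels–Alder reaction of a 2-silyloxybutadiene (from but-3-en-2-one) with methyl acrylate. Ring order: oxirane, oxolane, oxane in fragment 1; the cyclohexene is formed independently in fragment 2.

Assumption: the (R)-diphenylprolinol-derived catalyst of step 7 delivers the (S)-ester; if the sense is opposite, its commercial antipode is used.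
Assumption: (S)-2-methylglycidol, prenyl chloride, but-3-en-2-one and methyl acrylate are bought; the L-fructose-derived Shi ketone is a purchased catalyst.

## Route

Step 1
Reactants: 1 (S)-2-methylglycidol; 2 prenyl chloride (1-chloro-3-methylbut-2-ene)
Product: 4 (2R)-2,6-dimethylhept-5-ene-1,2-diol, via prenylmagnesium chloride 3 (not isolated)
Conditions: 2, Mg, THF, 0 °C; separately 1, MeMgCl (1.0 equiv), THF, −40 °C; then 3 (1.5 equiv), CuI (10 mol %), −40 to 0 °C; aq NH4Cl
Reagents that add atoms: none
Why: Copper-catalysed SN2 epoxide opening at the unhindered CH2 through the primary (α) carbon of the prenyl nucleophile; the quaternary carbinol centre of 1 is not touched, and Payne migration of this alkoxide is degenerate, so configuration is retained.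

Step 2
Reactants: 4 (2R)-2,6-dimethylhept-5-ene-1,2-diol
Product: 5 (2R)-2-hydroxy-2,6-dimethylhept-5-enal
Conditions: IBX (1.3 equiv), DMSO, 23 °C
Reagents that add atoms: none
Why: IBX oxidation takes the primary alcohol of a 1,2-diol to the aldehyde without glycol cleavage; the tertiary alcohol and the alkene are inert, and the α-carbon has no hydrogen, so it cannot epimerise.

Step 3
Reactants: 5 (2R)-2-hydroxy-2,6-dimethylhept-5-enal
Product: 6 (3R)-3,7-dimethyloct-6-en-1-yn-3-ol ((R)-dehydrolinalool)
Conditions: dimethyl (1-diazo-2-oxopropyl)phosphonate (1.3 equiv), K2CO3 (2 equiv), MeOH, 0 to 23 °C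
Reagents that add atoms: Ohira–Bestmann reagent, dimethyl (1-diazo-2-oxopropyl)phosphonate, CC(=O)C(=[N+]=[N-])P(=O)(OC)OC
Why: Seyferth–Gilbert homologation (Ohira–Bestmann variant) turns the non-enolisable aldehyde into the terminal alkyne under mild base, leaving the stereocentre untouched.

Step 4
Reactants: 6 (3R)-3,7-dimethyloct-6-en-1-yn-3-ol
Product: 8 2-[(2R,5R)-5-ethynyl-5-methyloxolan-2-yl]propan-2-ol, via epoxy alcohol 7 (not isolated)
Conditions: L-fructose-derived Shi ketone (30 mol %), KHSO5 (as 2KHSO5·KHSO4·K2SO4), K2CO3, Bu4NHSO4, MeCN/CH2(OMe)2/aq Na2B4O7 buffer, 0 °C; then CSA (5 mol %), CH2Cl2, 0 °C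
Reagents that add atoms: potassium peroxymonosulfate, [K+].[O-]S(=O)(=O)OO
Why: Shi asymmetric epoxidation of the trisubstituted alkene gives the (S)-epoxide with this catalyst antipode and leaves the alkyne alone; acid-catalysed 5-exo-tet opening by the tertiary hydroxyl then inverts the secondary carbon, setting C2 as R, trans to the ethynyl group, and the minor 6-endo oxanol is removed by chromatography.

Step 5
Reactants: 8 2-[(2R,5R)-5-ethynyl-5-methyloxolan-2-yl]propan-2-ol
Product: 11 (3S,6R)-3-bromo-6-ethynyl-2,2,6-trimethyloxane, via bicyclic oxonium bromide 9 (not isolated), via tertiary bromide 10 (not isolated)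
Conditions: Me3SiBr (2.2 equiv), CH2Cl2, −40 to 0 °C; then ZnBr2 (0.3 equiv), MeNO2/CH2Cl2 1:1, 0 to 23 °C, followed by 1H NMR
Reagents that add atoms: bromotrimethylsilane, C[Si](C)(C)Br
Why: Proposed new method: deoxybrominative oxolane-to-oxane ring expansion under halide-rebound control, in which Me3SiBr/HBr ionises the tertiary C–O bond with participation of the ring oxygen to give the 1-oxoniabicyclo[3.1.0]hexane 9; bromide adds fastest at the tertiary carbon to give 10, but ZnBr2 re-ionises that bromide reversibly and the retained HBr returns any isopropenyl elimination product to the same manifold, whereas the slower SN2 attack at the secondary ring carbon, anti to its C–O bond with clean inversion (R carbinyl ether carbon becomes the S C–Br centre), gives the neopentyl-type secondary bromide 11, which does not re-ionise under these conditions and is favoured by loss of oxolane strain (about 4 to 5 kcal/mol) and by placing oxygen on the tertiary and bromine on the secondary carbon, so the equilibrium drains to 11; the electron-poor ethynyl group suppresses ionisation at the quaternary C–O bond; the closest known reaction types are the Zn(OAc)2-promoted expansion of oxolan-2-yl carbinyl sulfonates to oxan-3-yl acetates via bicyclic oxonium ions, the prolinol to 3-halopiperidine expansion via aziridinium ions under thermodynamic control, and the kinetic 5-exo to thermodynamic 6-endo isomerisation known from selenoetherification.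

Step 6
Reactants: 12 but-3-en-2-one (methyl vinyl ketone)
Product: 13 2-(triisopropylsilyloxy)buta-1,3-diene
Conditions: i-Pr3SiOTf (1.05 equiv), Et3N (1.3 equiv), CH2Cl2, 0 °C
Reagents that add atoms: triisopropylsilyl trifluoromethanesulfonate, CC(C)[Si](OS(=O)(=O)C(F)(F)F)(C(C)C)C(C)C
Why: Soft enolisation and O-silylation on the methyl side of the enone gives the cross-conjugated silyloxydiene; no stereocentre is formed.

Step 7
Reactants: 13 2-(triisopropylsilyloxy)buta-1,3-diene; 14 methyl acrylate
Product: 15 methyl (1S)-4-(triisopropylsilyloxy)cyclohex-3-ene-1-carboxylate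
Conditions: oxazaborolidinium triflimide from (R)-α,α-diphenylprolinol, o-tolylboroxine and Tf2NH (10 mol %), CH2Cl2, −40 °C
Reagents that add atoms: none
Why: Catalytic enantioselective Diels–Alder reaction in which the 2-silyloxy group enforces the 1,4 ("para") regiochemistry and the chiral boron Lewis acid shields one face of the bound acrylate, setting the ring stereocentre (S); the position of the enol ether double bond fixes the later bromination site.

Step 8
Reactants: 15 methyl (1S)-4-(triisopropylsilyloxy)cyclohex-3-ene-1-carboxylate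
Product: 17 {[(4S)-4-ethynylcyclohex-1-en-1-yl]oxy}triisopropylsilane, via aldehyde 16 (not isolated)
Conditions: i-Bu2AlH (1.05 equiv), CH2Cl2, −78 °C; then MeOH, K2CO3 (2 equiv), dimethyl (1-diazo-2-oxopropyl)phosphonate (1.3 equiv), −78 to 0 °C
Reagents that add atoms: Ohira–Bestmann reagent, dimethyl (1-diazo-2-oxopropyl)phosphonate, CC(=O)C(=[N+]=[N-])P(=O)(OC)OC
Why: Partial ester reduction to the aluminium hemiacetal followed by Seyferth–Gilbert homologation in the same flask; the bulky silyl enol ether survives K2CO3/MeOH, and the simple α-branched aldehyde is consumed at 0 °C faster than it epimerises.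

Step 9
Reactants: 17 {[(4S)-4-ethynylcyclohex-1-en-1-yl]oxy}triisopropylsilane
Product: 19 {[(4S)-4-[(E)-1-iodoprop-1-en-2-yl]cyclohex-1-en-1-yl]oxy}triisopropylsilane, via alkenylalane 18 (not isolated)
Conditions: AlMe3 (2.5 equiv), Cp2ZrCl2 (25 mol %), CH2Cl2, 0 to 23 °C; then I2 (1.2 equiv), THF, −40 °C; prompt aq Na2S2O3 quench
Reagents that add atoms: trimethylaluminium, C[Al](C)C; iodine, II
Why: Negishi zirconium-catalysed methylalumination adds Me and Al syn with aluminium at the terminal carbon, and iodinolysis proceeds with retention, fixing the E trisubstituted alkene; the alkenyl–Al bond reacts with I2 far faster than the hindered enol ether.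

Step 10
Reactants: 19 {[(4S)-4-[(E)-1-iodoprop-1-en-2-yl]cyclohex-1-en-1-yl]oxy}triisopropylsilane
Product: 21 (2S,4S)-2-bromo-4-[(E)-1-iodoprop-1-en-2-yl]cyclohexan-1-one (cis), via trans-bromoketone 20 (not isolated)
Conditions: NBS (1.05 equiv), NaHCO3, THF, −78 to 0 °C; then LiBr (2 equiv), DMF, 23 °C, 6 h; chromatography, trans isomer returned to LiBr/DMF
Reagents that add atoms: N-bromosuccinimide, O=C1CCC(=O)N1Br; lithium bromide (bromide exchange), [Li+].[Br-]
Why: Electrophilic α-bromination of the silyl enol ether is regiospecific and much faster than attack on the iodoalkene; axial attack first gives the trans (axial) bromide 20, and fast SN2 bromide exchange at the α-keto carbon in polar DMF equilibrates it towards the diequatorial cis isomer 21 (about 2 to 3:1), which is separated.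

Step 11
Reactants: 21 (2S,4S)-2-bromo-4-[(E)-1-iodoprop-1-en-2-yl]cyclohexan-1-one
Product: 22 (1R,2S,4S)-2-bromo-4-[(E)-1-iodoprop-1-en-2-yl]-1-methylcyclohexan-1-ol
Conditions: MeMgBr (1.3 equiv), Et2O/toluene, −78 °C, 1 h; AcOH quench at −78 °C
Reagents that add atoms: methylmagnesium bromide, C[Mg]Br
Why: Grignard 1,2-addition to an α-haloketone places methyl trans to the halogen (equatorial attack on the chair with bromine and side chain equatorial), giving the axial hydroxyl cis to bromine, that is the syn-bromohydrin; the cold acidic quench prevents semipinacol ring contraction of the magnesium alkoxide, and the alkenyl iodide does not exchange at −78 °C.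

Step 12
Reactants: 11 (3S,6R)-3-bromo-6-ethynyl-2,2,6-trimethyloxane; 22 (1R,2S,4S)-2-bromo-4-[(E)-1-iodoprop-1-en-2-yl]-1-methylcyclohexan-1-ol
Product: 24 (1R,2S,4S)-2-bromo-4-{(2E,4E)-5-[(2R,5S)-5-bromo-2,6,6-trimethyloxan-2-yl]penta-2,4-dien-2-yl}-1-methylcyclohexan-1-ol (target), via alkenylboronate 23 (not isolated)
Conditions: 11, pinacolborane (1.5 equiv), Cp2ZrHCl (10 mol %), Et3N (10 mol %), 60 °C; volatiles removed; then 22, PdCl2(dppf) (5 mol %), K3PO4 (3 equiv, aq), THF, 23 °C
Reagents that add atoms: none
Why: Zirconium-catalysed syn hydroboration gives the (E)-alkenylboronate, and Suzuki–Miyaura coupling retains both alkene geometries; zerovalent palladium inserts into the alkenyl C–I bond much faster than into the two unactivated secondary C–Br bonds, and the free tertiary alcohol is tolerated.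

## Compound list

1 | (S)-2-methylglycidol, [(2S)-2-methyloxiran-2-yl]methanol | OC[C@@]1(C)CO1 | starting material
2 | prenyl chloride, 1-chloro-3-methylbut-2-ene | CC(C)=CCCl | starting material
3 | prenylmagnesium chloride | CC(C)=CC[Mg]Cl | intermediate
4 | (2R)-2,6-dimethylhept-5-ene-1,2-diol | OC[C@@](O)(C)CCC=C(C)C | intermediate
5 | (2R)-2-hydroxy-2,6-dimethylhept-5-enal | O=C[C@@](O)(C)CCC=C(C)C | intermediate
6 | (3R)-3,7-dimethyloct-6-en-1-yn-3-ol | C#C[C@@](O)(C)CCC=C(C)C | intermediate
7 | (3R)-5-[(2S)-3,3-dimethyloxiran-2-yl]-3-methylpent-1-yn-3-ol | C#C[C@@](O)(C)CC[C@@H]1OC1(C)C | intermediate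
8 | 2-[(2R,5R)-5-ethynyl-5-methyloxolan-2-yl]propan-2-ol | C#C[C@@]1(C)CC[C@H](C(C)(C)O)O1 | intermediate
9 | (2R,5R)-2-ethynyl-2,6,6-trimethyl-1-oxoniabicyclo[3.1.0]hexane bromide | C#C[C@@]1(C)CC[C@H]2[O+]1C2(C)C.[Br-] | intermediate
10 | (2R,5R)-5-(2-bromopropan-2-yl)-2-ethynyl-2-methyloxolane | C#C[C@@]1(C)CC[C@H](C(C)(C)Br)O1 | intermediate
11 | (3S,6R)-3-bromo-6-ethynyl-2,2,6-trimethyloxane | C#C[C@@]1(C)CC[C@H](Br)C(C)(C)O1 | intermediate
12 | but-3-en-2-one | C=CC(C)=O | starting material
13 | 2-(triisopropylsilyloxy)buta-1,3-diene | C=CC(=C)O[Si](C(C)C)(C(C)C)C(C)C | intermediate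
14 | methyl acrylate | C=CC(=O)OC | starting material
15 | methyl (1S)-4-(triisopropylsilyloxy)cyclohex-3-ene-1-carboxylate | COC(=O)[C@H]1CCC(O[Si](C(C)C)(C(C)C)C(C)C)=CC1 | intermediate
16 | (1S)-4-(triisopropylsilyloxy)cyclohex-3-ene-1-carbaldehyde | O=C[C@H]1CCC(O[Si](C(C)C)(C(C)C)C(C)C)=CC1 | intermediate
17 | {[(4S)-4-ethynylcyclohex-1-en-1-yl]oxy}triisopropylsilane | C#C[C@H]1CCC(O[Si](C(C)C)(C(C)C)C(C)C)=CC1 | intermediate
18 | dimethyl{(E)-2-[(1S)-4-(triisopropylsilyloxy)cyclohex-3-en-1-yl]prop-1-en-1-yl}alane | C/C(=C\[Al](C)C)[C@H]1CCC(O[Si](C(C)C)(C(C)C)C(C)C)=CC1 | intermediate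
19 | {[(4S)-4-[(E)-1-iodoprop-1-en-2-yl]cyclohex-1-en-1-yl]oxy}triisopropylsilane | C/C(=C\I)[C@H]1CCC(O[Si](C(C)C)(C(C)C)C(C)C)=CC1 | intermediate
20 | (2R,4S)-2-bromo-4-[(E)-1-iodoprop-1-en-2-yl]cyclohexan-1-one (trans, axial Br) | C/C(=C\I)[C@H]1CCC(=O)[C@H](Br)C1 | intermediate
21 | (2S,4S)-2-bromo-4-[(E)-1-iodoprop-1-en-2-yl]cyclohexan-1-one (cis, equatorial Br) | C/C(=C\I)[C@H]1CCC(=O)[C@@H](Br)C1 | intermediate
22 | (1R,2S,4S)-2-bromo-4-[(E)-1-iodoprop-1-en-2-yl]-1-methylcyclohexan-1-ol | C/C(=C\I)[C@H]1CC[C@@](C)(O)[C@@H](Br)C1 | intermediate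
23 | 2-{(E)-2-[(2R,5S)-5-bromo-2,6,6-trimethyloxan-2-yl]ethenyl}-4,4,5,5-tetramethyl-1,3,2-dioxaborolane | CC1(C)OB(/C=C/[C@@]2(C)CC[C@H](Br)C(C)(C)O2)OC1(C)C | intermediate
24 | (1R,2S,4S)-2-bromo-4-{(2E,4E)-5-[(2R,5S)-5-bromo-2,6,6-trimethyloxan-2-yl]penta-2,4-dien-2-yl}-1-methylcyclohexan-1-ol | C/C(=C\C=C\[C@@]1(C)CC[C@H](Br)C(C)(C)O1)[C@H]1CC[C@@](C)(O)[C@@H](Br)C1 | target

## Step count and risks

Total step count: 12. Longest linear sequence: 7 (steps 6 to 12). Fragment 1 needs steps 1 to 5 and joins at step 12.

**Step 5 (the proposed ring expansion).**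
- Failure modes: the reaction stops at 10; HBr is lost to give the isopropenyl oxolane; or a 1,2-hydride shift leads to an oxocarbenium ion.
- The fallback uses known chemistry. It sets out from 6 and comes back at 11, skipping steps 4 and 5.
- Compound 6 is treated with 2,4,4,6-tetrabromocyclohexa-2,5-dienone in MeNO2 at 0 °C, or with NBS in (CF3)2CHOH, for a direct 6-endo bromoetherification by the tertiary hydroxyl.
- This gives 11 together with its C3 epimer and the two 5-exo oxolanes. About 15 to 25 % of 11 is expected after chromatography.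
- The C–Br centre is then set only by chair preference and by separation.
- This fallback makes no compound outside the list (none F0).

**Step 10 (only a modest preference for the equatorial bromide).**
- The fallback replaces electrophilic bromination by an oxygen-then-bromide sequence. It sets out from 19 and comes back at 21.
- Bis(4-nitrobenzenesulfonyl) peroxide in EtOAc at 0 °C attacks the enol ether axially and gives the trans (axial) (1R,5S)-5-[(E)-1-iodoprop-1-en-2-yl]-2-oxocyclohexyl 4-nitrobenzenesulfonate F1.
- Exactly one equivalent of LiBr in acetone at 0 °C then displaces the nosylate by SN2 with inversion, giving the equatorial bromide 21.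
- Nosylate leaves far faster than bromide and no free bromide remains at the end, so 21 is not epimerised.

**Step 7 (enantioselectivity of the catalytic Diels–Alder reaction with this diene and a simple acrylate).**
- The fallback uses a covalently bound auxiliary. It sets out from 13 and comes back at 15.
- (R)-4-Benzyloxazolidin-2-one is lithiated with n-BuLi and acylated with commercial acryloyl chloride to (R)-3-acryloyl-4-benzyl-1,3-oxazolidin-2-one F2.
- Et2AlCl (1.4 equiv) in CH2Cl2 at −78 °C chelates the imide in its s-cis form, and 13 adds to the face opposite the benzyl group. The product is (R)-4-benzyl-3-{[(1S)-4-(triisopropylsilyloxy)cyclohex-3-en-1-yl]carbonyl}-1,3-oxazolidin-2-one F3.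
- MeOMgBr in MeOH/CH2Cl2 at 0 °C transesterifies F3 to 15 and releases the auxiliary for reuse.

## Further compounds

F0 | step 5 | none | none
F1 | step 10 | (1R,5S)-5-[(E)-1-iodoprop-1-en-2-yl]-2-oxocyclohexyl 4-nitrobenzenesulfonate | C/C(=C\I)[C@H]1CCC(=O)[C@H](OS(=O)(=O)c2ccc(cc2)[N+](=O)[O-])C1
F2 | step 7 | (R)-3-acryloyl-4-benzyl-1,3-oxazolidin-2-one | C=CC(=O)N1[C@H](Cc2ccccc2)COC1=O
F3 | step 7 | (R)-4-benzyl-3-{[(1S)-4-(triisopropylsilyloxy)cyclohex-3-en-1-yl]carbonyl}-1,3-oxazolidin-2-one | O=C([C@H]1CCC(O[Si](C(C)C)(C(C)C)C(C)C)=CC1)N1[C@H](Cc2ccccc2)COC1=O
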